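**Plan**

- Retrosynthesis first removes the C2–Br and C3–Br bonds and the C2=C3 unsaturation, then the N-acetyl group, leading back to 1-acetyl-4,6-dibromoindoline. The benzene ring is then cut at C3a–C7a and C4–C5.
- Enabling feature: the benzene ring has Br at C4 and C6 and H at C5 and C7. C7a, C7, C6 and C5 map onto C3, C4, C5 and C6 of 5-bromopyridazin-3-amine, and C3a/C4 map onto a bromoalkyne held to nitrogen by the N1–C2–C3 chain.
- Forward: the aminopyridazine is N-acetylated, N-alkylated with 4-bromobut-1-yne, and the alkyne terminus is brominated.
- One thermal step then closes the five-membered ring and the benzene ring together with loss of N2. Amide hydrolysis, dehydrogenation to the pyrrole ring and bromination at C3 then C2 complete the target.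
- Stereochemistry: the target is achiral. The only stereocentres on the route are the two bridgeheads of the transient cycloadduct, and they vanish with N2.

Key step: step 4

Assumption: 5-bromopyridazin-3-amine and 4-bromobut-1-yne are taken as purchasable, and the amidate of 2 is assumed to alkylate mainly at the exocyclic nitrogen, as 2-acylaminoazines normally do.

**Route**

Step 1
Reactants: 1 5-bromopyridazin-3-amine
Product: 2 N-(5-bromopyridazin-3-yl)acetamide
Conditions: Ac2O (1.3 equiv), pyridine, CH2Cl2, rt → 40 °C
Reagents that add atoms: acetic anhydride, CC(=O)OC(C)=O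
Why: N-acylation (nucleophilic acyl substitution) of the exocyclic amino group of an aminoazine with acetic anhydride is routine and should stop at the monoacetamide when the anhydride is limited.

Step 2
Reactants: 2 N-(5-bromopyridazin-3-yl)acetamide; 3 4-bromobut-1-yne
Product: 4 N-(5-bromopyridazin-3-yl)-N-(but-3-yn-1-yl)acetamide
Conditions: Cs2CO3 (1.5 equiv), 3 (2 equiv), DMF, rt → 45 °C
Reagents that add atoms: none
Why: SN2 N-alkylation of an N-heteroaryl acetamide, whose N–H is acidified by the acetyl group and the diazine, with a primary bromide; the mild carbonate base and moderate temperature are chosen to hold back E2 elimination of the homopropargyl bromide and substitution of the C5 bromine.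

Step 3
Reactants: 4 N-(5-bromopyridazin-3-yl)-N-(but-3-yn-1-yl)acetamide
Product: 5 N-(4-bromobut-3-yn-1-yl)-N-(5-bromopyridazin-3-yl)acetamide
Conditions: NBS (1.1 equiv), AgNO3 (10 mol%), acetone, rt, dark
Reagents that add atoms: N-bromosuccinimide, O=C1CCC(=O)N1Br
Why: Silver-catalysed electrophilic bromination of a terminal alkyne C–H with NBS is a standard route to 1-bromoalkynes, and the electron-poor diazine and the tertiary amide should be inert to NBS under these conditions.

Step 4
Reactants: 5 N-(4-bromobut-3-yn-1-yl)-N-(5-bromopyridazin-3-yl)acetamide
Product: 7 1-acetyl-4,6-dibromoindoline, via azo-bridged cycloadduct 6 (not isolated)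
Conditions: 1,3,5-triisopropylbenzene (0.01 M, degassed), BHT (cat.), Ar, sealed vessel, 200 °C
Reagents that add atoms: none
Why: On heating, the pyridazine acts as the electron-poor 4π component (C3=C4–C5=C6) and the tethered bromoalkyne as the 2π component of an intramolecular inverse-electron-demand Diels–Alder reaction, the internal alkyne carbon bonding to C3 and the bromine-bearing carbon to C6 to give azo-bridged adduct 6, which loses N2 by retro-Diels–Alder reaction and so becomes the benzene ring. The closest known reaction is the thermal cyclisation of N-acyl-N-(but-3-ynyl)pyridazin-3-amines to N-acylindolines at 200–230 °C, from which this substrate differs only in the bromine atoms on the alkyne terminus and on C5 of the diazine. The five-membered ring closes by formation of the C3a–C7a bond, the three-atom N–CH2–CH2 tether delivering the alkyne to C3 through a fused five-membered array, and the six-membered carbocycle closes in the same [4+2] event through C3a–C7a and C4–C5 and is aromatised by the cycloreversion. No stereocentre is created in 7, since the two bridgehead centres of racemic 6 disappear with N2. The step needs one regiochemical outcome, alkyne bromine at C4 and diazine bromine at C6, and the short tether secures it because the internal alkyne carbon can reach only C3, which forces the bromine-bearing terminus onto C6. The C5 bromine and the N-acetyl group, which withholds the nitrogen lone pair from the ring, lower the diazine LUMO, while high dilution, exclusion of oxygen and a radical inhibitor are meant to protect the bromoalkyne at this temperature.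

Step 5
Reactants: 7 1-acetyl-4,6-dibromoindoline
Product: 8 4,6-dibromoindoline
Conditions: 6 M HCl (aq), EtOH, reflux; then NaOH (aq) to pH 9
Reagents that add atoms: none
Why: Acid-catalysed amide hydrolysis is the usual way to free an N-acetylindoline, and the aryl bromides are inert to hot aqueous acid.

Step 6
Reactants: 8 4,6-dibromoindoline
Product: 9 4,6-dibromo-1H-indole
Conditions: DDQ (1.1 equiv), toluene, rt → 60 °C
Reagents that add atoms: none
Why: Quinone dehydrogenation of an indoline to the indole (hydride abstraction at C2 followed by proton loss) is well established and is driven by formation of the aromatic pyrrole ring.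

Step 7
Reactants: 9 4,6-dibromo-1H-indole
Product: 11 2,3,4,6-tetrabromo-1H-indole, via 3,4,6-tribromo-1H-indole 10 (not isolated)
Conditions: NBS (2.05 equiv), THF, −78 °C → rt, dark
Reagents that add atoms: N-bromosuccinimide, O=C1CCC(=O)N1Br
Why: Electrophilic aromatic substitution of an N–H indole with NBS takes place first at C3 and then, with a second equivalent, at C2 of the 3-bromoindole, a known route to 2,3-dibromoindoles; the benzene ring already carries two deactivating bromines, so C5 and C7 should stay untouched when the reagent is limited.

**Compound list**

1 | 5-bromopyridazin-3-amine | Nc1cc(Br)cnn1 | starting material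
2 | N-(5-bromopyridazin-3-yl)acetamide | CC(=O)Nc1cc(Br)cnn1 | intermediate
3 | 4-bromobut-1-yne | BrCCC#C | starting material
4 | N-(5-bromopyridazin-3-yl)-N-(but-3-yn-1-yl)acetamide | CC(=O)N(CCC#C)c1cc(Br)cnn1 | intermediate
5 | N-(4-bromobut-3-yn-1-yl)-N-(5-bromopyridazin-3-yl)acetamide | CC(=O)N(CCC#CBr)c1cc(Br)cnn1 | intermediate
6 | azo-bridged cycloadduct, 1-acetyl-4,6-dibromo-2,3-dihydro-5H-5,7a-epidiazenoindole (racemic, formed in the flask only) | CC(=O)N1CCC2=C(Br)C3C(Br)=CC12N=N3 | intermediate
7 | 1-acetyl-4,6-dibromoindoline | CC(=O)N1CCc2c(Br)cc(Br)cc21 | intermediate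
8 | 4,6-dibromoindoline | Brc1cc(Br)c2c(c1)NCC2 | intermediate
9 | 4,6-dibromo-1H-indole | Brc1cc(Br)c2cc[nH]c2c1 | intermediate
10 | 3,4,6-tribromo-1H-indole (formed in the flask only) | Brc1cc(Br)c2c(Br)c[nH]c2c1 | intermediate
11 | 2,3,4,6-tetrabromo-1H-indole | Brc1cc(Br)c2c(Br)c(Br)[nH]c2c1 | target

**Count and risks**

Total step count: 7. Longest linear sequence: 7 steps (1 → 11).

Steps most likely to fail:

1. Step 4. The bromoalkyne may degrade at 200 °C (C–Br homolysis, oligomerisation, attack by a diazine nitrogen) faster than the disubstituted alkyne cyclises. Fallback, setting out from 4: the terminal alkyne would be stannylated with Bu3SnNMe2 (neat, 60 °C) to give N-(5-bromopyridazin-3-yl)-N-[4-(tributylstannyl)but-3-yn-1-yl]acetamide F1. Its electron-rich stannylalkyne, a dienophile class known for azine cycloadditions, should undergo the same intramolecular cycloaddition and N2 loss in 1,3,5-triisopropylbenzene at about 200 °C to give 1-acetyl-6-bromo-4-(tributylstannyl)indoline F2. Ipso-bromodestannylation with Br2 in CH2Cl2 at −78 °C should outrun bromination at any C–H position and comes back to the route at 7. A stannane is preferred to a silane here because a silane at C4, meta to nitrogen, would have to compete with the nitrogen-activated C5 and C7 positions.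

2. Step 2. The amidate may alkylate at ring nitrogen N2 instead of the amide nitrogen, the bromide may lose HBr to the base, or the amidate may displace the C5 bromine of a second molecule. Fallback, setting out from 1: Boc2O with catalytic DMAP in THF would give tert-butyl (5-bromopyridazin-3-yl)carbamate F3. A Mitsunobu reaction with but-3-yn-1-ol (PPh3, DIAD, THF), which needs no base and no alkyl halide, would give tert-butyl (5-bromopyridazin-3-yl)(but-3-yn-1-yl)carbamate F4. TFA in CH2Cl2 would free 5-bromo-N-(but-3-yn-1-yl)pyridazin-3-amine F5, and acetylation with Ac2O in pyridine at 80 °C comes back to the route at 4.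

3. Step 7. The unprotected indole may be over-oxidised by NBS, bromination at C2 may stall on the electron-poor 3-bromoindole, or the product may decompose under the HBr formed. Fallback, setting out from 9: NCS in DMF at rt would give 4,6-dibromo-3-chloro-1H-indole F6. Hydrolysis in H3PO4 and 2-methoxyethanol at reflux would give 4,6-dibromoindolin-2-one F7. POBr3 and imidazole in 1,2-dichloroethane at reflux would convert the lactam into 2,4,6-tribromo-1H-indole F8, so that the C2 bromine comes from the carbonyl group instead of from an electrophilic substitution. A single equivalent of NBS in THF at −78 °C would then brominate the free C3 and arrive at target 11.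

**Further compounds**

F1 | step 4 | N-(5-bromopyridazin-3-yl)-N-[4-(tributylstannyl)but-3-yn-1-yl]acetamide | CC(=O)N(CCC#C[Sn](CCCC)(CCCC)CCCC)c1cc(Br)cnn1
F2 | step 4 | 1-acetyl-6-bromo-4-(tributylstannyl)indoline | CC(=O)N1CCc2c([Sn](CCCC)(CCCC)CCCC)cc(Br)cc21
F3 | step 2 | tert-butyl (5-bromopyridazin-3-yl)carbamate | CC(C)(C)OC(=O)Nc1cc(Br)cnn1
F4 | step 2 | tert-butyl (5-bromopyridazin-3-yl)(but-3-yn-1-yl)carbamate | CC(C)(C)OC(=O)N(CCC#C)c1cc(Br)cnn1
F5 | step 2 | 5-bromo-N-(but-3-yn-1-yl)pyridazin-3-amine | C#CCCNc1cc(Br)cnn1
F6 | step 7 | 4,6-dibromo-3-chloro-1H-indole | Clc1c[nH]c2cc(Br)cc(Br)c12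
F7 | step 7 | 4,6-dibromoindolin-2-one | O=C1Cc2c(Br)cc(Br)cc2N1
F8 | step 7 | 2,4,6-tribromo-1H-indole | Brc1cc2c(Br)cc(Br)cc2[nH]1
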